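The readings stem from a simulated flask with constants of no real substance; scatter was added.

At 68 min the product reading of the south-east run leaves 0.0396 M of substrate, the leftover of the limiting reagent, since that charge holds less substrate than reagent. The north-west flask repeats this charge, so its question is how much of that leftover goes in a further 102 min.

all flasks: free catalyst 3.00 × 10⁻⁴ M
- south-east: substrate 0.150 M; reagent 0.225 M
- south-west: substrate 0.0900 M; reagent 0.165 M
- north-east: substrate 0.150 M; reagent 0.110 M
- north-west: substrate 0.150 M; reagent 0.225 M; time 170 min

| run | time / min | [product] / M |
|---|---|---|
| south-east run | 11 | 0.0120 |
| south-east run | 23 | 0.0329 |
| south-east run | 34 | 0.0545 |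
| south-east run | 45 | 0.0771 |
| south-east run | 57 | 0.0983 |
| south-east run | 68 | 0.1104 |
| south-west run | 11 | 0.0050 |
| south-west run | 23 | 0.0138 |
| south-west run | 34 | 0.0221 |
| south-west run | 45 | 0.0301 |
| south-west run | 57 | 0.0380 |
| south-west run | 68 | 0.0447 |
| north-east run | 11 | 0.0104 |
| north-east run | 23 | 0.0217 |
| north-east run | 34 | 0.0340 |
| north-east run | 45 | 0.0451 |
| north-east run | 57 | 0.0558 |
| north-east run | 68 | 0.0658 |

(scatter of a reading: 0.001 M)

- order of the initial rate in [reagent], near the charge of the south-east run, the rate being that where two percent of its substrate are product
- order of the initial rate in [substrate], near the charge of the south-east run, the rate being that where two percent of its substrate are product (one fixed amount of product, the same in the runs compared)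
- the south-west run starts with 0.0600 M less of substrate and of reagent than the south-east run, and with no product. Compared where both hold the same amount of substrate, once fifteen percent of what the south-west run was charged with has turned into product, is the south-west run faster, slower or alike (within a tenth)?
- product in the north-west run at 170 min, as a share of the substrate charged

- Overall: substrate + reagent -> product, with free catalyst as catalyst.
- Constant volume, constant temperature.
- The analysis sees a species whether free or bound.
- An order is taken over about fifteen percent of the charge, up and down.

The reckoning here replaces the end of the south-east curve by its mean. Over the last interval of that run, the rate of product formation divided by the mean substrate left is the fractional rate of the leftover, and the readings give 0.0241 min⁻¹. The logarithm of the two leftovers gives 0.0242 min⁻¹ over the same interval, so taking the mean costs little, while the scatter of the two readings shifts the fractional rate by 11.7 %. Held constant, which is the wager of this estimate, that fractional rate leaves 0.00339 M of substrate in the north-west flask at 170 min, so the product is 97.7 % of the charge, or 97.0 % with the fractional rate one scatter lower.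

The forecast gives orders of 0.2 in reagent and 1.4 in substrate, a south-west run that is slower, and 94 %, lower than this reckoning, “assuming no catalyst death”.

The simulation gives orders of 0.25 in reagent and 1.0 in substrate, a south-west run that is slower, and 98.3 % in the north-west flask.

    free catalyst + reagent ⇌ catalyst-reagent complex, settled at all times (59.00 L mol⁻¹)
    catalyst-reagent complex + substrate → product + free catalyst (29.10 L mol⁻¹ min⁻¹)
    free catalyst + impurity → spent catalyst
    substrate + reagent + product → 2 product (1.842 L² mol⁻² min⁻¹)

That 98.3 % leaves 0.00253 M of substrate in the north-west flask, so from the south-east leftover the fractional rate averaged 0.0270 min⁻¹, above the 0.0241 min⁻¹ read from the last interval. At the point asked about, where the south-west and south-east runs hold the same substrate, the south-west rate is 0.35 of the south-east rate, so at that point their fractional rates stand in that ratio too. The north-east run charges less reagent than substrate, so there the substrate is not the limiting one, but the last interval of that run still gives a fractional rate of its substrate, 0.0102 min⁻¹; carried from 68 min to the point where product is half of the substrate charged, it gives 79.4 min, and the north-east run gets there at 80.5 min.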